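**Retrosynthetic overview**
1. Target ⇒ (acetonide hydrolysis, C5 chlorination) bis-acetonide 21 ⇒ intramolecular Heck closure of the pyran ring through the C4–C4a bond of the (Z)-β-bromo dienyl enol ether 20.
2. Enabling feature: the carbocycle holds the enone C4a=C5–C6=O with an unsubstituted β-carbon C4a, 1,6 to vinylic C4 across the C1–O2–C3 enol-ether bridge. The target's pyran ring is a 4H-pyran-4-ylidene, and its C3=C4 and C4a=C5 bonds are exactly those left by carbopalladation and β-hydride elimination.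
3. 20 ⇒ vinylogous acid 19 (C1–OH) + bromoenyne 10, joined at O2–C3 by anti O–H addition to the 1-bromoalkyne.
4. 19 ⇒ enantioselective Diels–Alder adduct of 2-bromoacrolein and a 2-silyloxy diene: Br on C8a fixes the quaternary centre, steers the cis-dihydroxylation of C7=C8 and finally leaves as HBr. 10 ⇒ L-isoleucine, whose C1, C2, C3 become C3', C4', C5'.
5. Ring order: carbocycle first (Diels–Alder, step 9), pyran ring last (Heck, step 15).

Key step: step 15

Remark: atoms are numbered as in 6H-isochromene (C1, O2, C3, C4, C4a, C5–C8, C8a) and C1'–C7' in the heptenyl chain; 2-bromoacrolein is taken as a purchasable reagent, distilled before use.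

**Step 1**
Reactants: 1 L-isoleucine
Product: 2 (2S,3S)-2-hydroxy-3-methylpentanoic acid
Conditions: NaNO2, 1 M H2SO4, H2O, 0 °C → rt
Reagents that add atoms: water (O)
Why: Diazotisation of the α-amino acid goes with net retention through the α-lactone (double inversion), so the (2S,3S) centres of the chiral pool become C4' and C5'.

**Step 2**
Reactants: 2 (2S,3S)-2-hydroxy-3-methylpentanoic acid
Product: 3 (2S,3S)-2-hydroxy-N-methoxy-N,3-dimethylpentanamide
Conditions: MeNHOMe·HCl, EDC·HCl, HOBt (cat.), N-methylmorpholine, CH2Cl2, 0 °C → rt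
Reagents that add atoms: N,O-dimethylhydroxylamine hydrochloride (CNOC.Cl)
Why: Carbodiimide amidation gives the N-methoxy-N-methylamide without touching either stereocentre, the amine outrunning the free α-hydroxyl.

**Step 3**
Reactants: 3 (2S,3S)-2-hydroxy-N-methoxy-N,3-dimethylpentanamide; 4 1,4-bis(trimethylsilyl)buta-1,3-diyne
Product: 6 (6S,7S)-6-hydroxy-7-methyl-1-(trimethylsilyl)nona-1,3-diyn-5-one, via lithium 4-(trimethylsilyl)buta-1,3-diynide 5 (not isolated)
Conditions: 4 (2.3 equiv), MeLi·LiBr (2.2 equiv), THF, 0 °C → rt; then 3, −78 → −30 °C; aq. NH4Cl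
Reagents that add atoms: none
Why: Monodesilylation gives the lithium diynide; one equivalent deprotonates the hydroxyl and the second adds once to the amide, because the chelated tetrahedral intermediate survives until work-up (acyl substitution of an N-methoxy-N-methylamide).

**Step 4**
Reactants: 6 (6S,7S)-6-hydroxy-7-methyl-1-(trimethylsilyl)nona-1,3-diyn-5-one
Product: 7 (5R,6S,7S)-5,7-dimethyl-1-(trimethylsilyl)nona-1,3-diyne-5,6-diol
Conditions: MeMgBr (3 equiv), THF/CH2Cl2, −78 °C; aq. NH4Cl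
Reagents that add atoms: methylmagnesium bromide (C[Mg]Br)
Why: Chelation-controlled Grignard 1,2-addition: the magnesium alkoxide and the ketone oxygen form a five-membered chelate and methyl enters from the face of the small α-hydrogen, anti to the sec-butyl group, which sets C3' as (R).

**Step 5**
Reactants: 7 (5R,6S,7S)-5,7-dimethyl-1-(trimethylsilyl)nona-1,3-diyne-5,6-diol
Product: 8 (3E,5R,6S,7S)-5,7-dimethyl-1-(trimethylsilyl)non-3-en-1-yne-5,6-diol
Conditions: NaAlH2(OCH2CH2OMe)2 (4 equiv), THF, 0 °C → rt; aq. potassium sodium tartrate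
Reagents that add atoms: none
Why: Alkoxide-directed trans-hydroalumination of the triple bond next to the tertiary carbinol, then protonolysis, gives the (E)-enyne and leaves the remote silylalkyne alone.

**Step 6**
Reactants: 8 (3E,5R,6S,7S)-5,7-dimethyl-1-(trimethylsilyl)non-3-en-1-yne-5,6-diol
Product: 9 trimethyl{(3E)-4-[(4R,5S)-5-[(2S)-butan-2-yl]-2,2,4-trimethyl-1,3-dioxolan-4-yl]but-3-en-1-yn-1-yl}silane
Conditions: 2-methoxypropene, PPTS (cat.), CH2Cl2, 0 °C
Reagents that add atoms: 2-methoxypropene (COC(C)=C)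
Why: Mild acid-catalysed acetonide formation protects the vicinal diol without ionising the tertiary allylic alcohol.

**Step 7**
Reactants: 9 trimethyl{(3E)-4-[(4R,5S)-5-[(2S)-butan-2-yl]-2,2,4-trimethyl-1,3-dioxolan-4-yl]but-3-en-1-yn-1-yl}silane
Product: 10 (4R,5S)-4-[(1E)-4-bromobut-1-en-3-yn-1-yl]-5-[(2S)-butan-2-yl]-2,2,4-trimethyl-1,3-dioxolane
Conditions: NBS, AgNO3 (20 mol %), acetone, rt, dark
Reagents that add atoms: N-bromosuccinimide (O=C1CCC(=O)N1Br)
Why: Silver-catalysed desilylative bromination (silver acetylide, then electrophilic bromine) converts the alkynylsilane directly into the 1-bromoalkyne.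

**Step 8**
Reactants: 11 3-methylbut-3-en-2-one
Product: 12 triisopropyl[(3-methylbuta-1,3-dien-2-yl)oxy]silane
Conditions: TIPSOTf, Et3N, CH2Cl2, 0 °C → rt
Reagents that add atoms: triisopropylsilyl trifluoromethanesulfonate (CC(C)[Si](C(C)C)(C(C)C)OS(=O)(=O)C(F)(F)F)
Why: Soft enolisation and O-silylation of the methyl ketone give the 2-silyloxy diene.

**Step 9**
Reactants: 12 triisopropyl[(3-methylbuta-1,3-dien-2-yl)oxy]silane; 13 2-bromoprop-2-enal
Product: 14 (1R)-1-bromo-3-methyl-4-[(triisopropylsilyl)oxy]cyclohex-3-ene-1-carbaldehyde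
Conditions: (S)-3,3-diphenyl-1-(o-tolyl)tetrahydro-1H,3H-pyrrolo[1,2-c][1,3,2]oxazaborole protonated with HNTf2 (10 mol %), CH2Cl2, −78 °C
Reagents that add atoms: none
Why: Lewis-acid-catalysed enantioselective Diels–Alder reaction: the silyloxy group directs "para" bond formation (C6 para to C8a) and the diene adds to the Cα-Re face of the boron-bound s-trans enal, setting quaternary C8a as (R); the (S)-prolinol-derived catalyst is expected to expose that face, and its enantiomer is used if the sense proves opposite.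

**Step 10**
Reactants: 14 (1R)-1-bromo-3-methyl-4-[(triisopropylsilyl)oxy]cyclohex-3-ene-1-carbaldehyde
Product: 15 (1R)-1-bromo-3-methyl-4-oxocyclohex-2-ene-1-carbaldehyde
Conditions: Pd(OAc)2 (1.1 equiv), MeCN, rt
Reagents that add atoms: none
Why: Saegusa–Ito oxidation of the regiodefined silyl enol ether (palladium enolate, β-hydride elimination towards ring C8) gives the C7=C8 enone.

**Step 11**
Reactants: 15 (1R)-1-bromo-3-methyl-4-oxocyclohex-2-ene-1-carbaldehyde
Product: 16 (1R,2R,3S)-1-bromo-2,3-dihydroxy-3-methyl-4-oxocyclohexane-1-carbaldehyde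
Conditions: OsO4 (5 mol %), NMO (1.5 equiv), citric acid (0.75 equiv), acetone/H2O, rt
Reagents that add atoms: N-methylmorpholine N-oxide (C[N+]1([O-])CCOCC1); water (O)
Why: Catalytic syn-dihydroxylation should occur anti to the large, pseudo-axial allylic bromine on C8a, which makes the C7/C8 diol cis, trans to Br, and relays the C8a configuration into the two permanent ring stereocentres.

**Step 12**
Reactants: 16 (1R,2R,3S)-1-bromo-2,3-dihydroxy-3-methyl-4-oxocyclohexane-1-carbaldehyde
Product: 17 (3aR,4R,7aS)-4-bromo-2,2,7a-trimethyl-7-oxohexahydro-1,3-benzodioxole-4-carbaldehyde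
Conditions: 2-methoxypropene, PPTS (cat.), CH2Cl2, 0 °C → rt
Reagents that add atoms: 2-methoxypropene (COC(C)=C)
Why: The cis-diol is locked as the five-membered acetonide, which also pulls any lactol with the cis aldehyde back to the open form.

**Step 13**
Reactants: 17 (3aR,4R,7aS)-4-bromo-2,2,7a-trimethyl-7-oxohexahydro-1,3-benzodioxole-4-carbaldehyde
Product: 19 (3aS,7aS)-4-(hydroxymethylidene)-2,2,7a-trimethyl-3a,4-dihydro-1,3-benzodioxol-7(7aH)-one, via conjugated enal tautomer 18 (not isolated)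
Conditions: DBU (2.2 equiv), THF, 0 °C → rt; aq. citric acid
Reagents that add atoms: none
Why: E2 dehydrobromination: only a hydrogen on C4a is anti-periplanar to the axial C–Br bond (H-8 is cis to bromine after step 11), so the C8a=C4a enal forms and its doubly activated C5 methylene tautomerises to the conjugated vinylogous acid; the tethered acetonide oxygen on C8 is a poor, reversibly re-adding leaving group.

**Step 14**
Reactants: 19 (3aS,7aS)-4-(hydroxymethylidene)-2,2,7a-trimethyl-3a,4-dihydro-1,3-benzodioxol-7(7aH)-one; 10 (4R,5S)-4-[(1E)-4-bromobut-1-en-3-yn-1-yl]-5-[(2S)-butan-2-yl]-2,2,4-trimethyl-1,3-dioxolane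
Product: 20 (3aS,4E,7aS)-4-[({(1Z,3E)-1-bromo-4-[(4R,5S)-5-[(2S)-butan-2-yl]-2,2,4-trimethyl-1,3-dioxolan-4-yl]buta-1,3-dien-2-yl}oxy)methylidene]-2,2,7a-trimethyl-3a,4-dihydro-1,3-benzodioxol-7(7aH)-one
Conditions: Ph3PAuNTf2 (5 mol %), toluene, rt → 45 °C, dark
Reagents that add atoms: none
Why: Proposed new method: the monovalent-gold π-complex of the 1-bromoalkyne should be attacked anti by the enol oxygen of the vinylogous carboxylic acid at the alkenyl-substituted carbon C3, and protodeauration then gives the (Z)-β-bromo enol ether with Br cis to O2, the unhindered C1 oxygen reacting rather than the C6 oxygen beside quaternary C7; the closest known reaction type is the gold- or silver-catalysed anti addition of carboxylic, phosphoric and sulfonic acids to 1-haloalkynes giving (Z)-β-halo enol esters, together with the base-mediated addition of phenols to 1-bromoalkynes.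

**Step 15**
Reactants: 20 (3aS,4E,7aS)-4-[({(1Z,3E)-1-bromo-4-[(4R,5S)-5-[(2S)-butan-2-yl]-2,2,4-trimethyl-1,3-dioxolan-4-yl]buta-1,3-dien-2-yl}oxy)methylidene]-2,2,7a-trimethyl-3a,4-dihydro-1,3-benzodioxol-7(7aH)-one
Product: 21 (7S,8S)-3-{(E)-2-[(4R,5S)-5-[(2S)-butan-2-yl]-2,2,4-trimethyl-1,3-dioxolan-4-yl]ethenyl}-7,8-(isopropylidenedioxy)-7-methyl-7,8-dihydro-6H-isochromen-6-one
Conditions: Pd(OAc)2 (10 mol %), PPh3 (25 mol %), Ag2CO3 (1.1 equiv), MeCN, 65 °C
Reagents that add atoms: none
Why: Zerovalent palladium inserts into the C4–Br bond and the vinylpalladium adds syn across C4a=C5 (new bond C4–C4a); the C5-bound palladium enolate equilibrates through its O-bound form so that β-hydride elimination of H-4a (or base-assisted loss of HPdBr) re-forms C4a=C5. The closest known reaction types are the intramolecular Heck vinylation of cyclic enones and the palladium-catalysed cyclisation of (Z)-2-bromovinyl ethers onto sp2 carbon. The pyran ring (O2, C1, C8a, C4a, C4, C3) is the only ring closed and it closes 6-exo-trig; attack on C1=C8a would be 5-endo and is disfavoured. No permanent stereocentre is made, since C4a is sp3 only in the alkylpalladium intermediate and C7 and C8 are not touched. The step needs Br cis to O2 at C3=C4, secured by the anti addition of step 14, and O2 cis to C4a at C1=C8a, which is the less hindered geometry of this push–pull diene and can equilibrate on warming; the amine-free Ag2CO3 conditions remove hydride donors and so suppress the reductive conjugate-addition outcome. One operation thus delivers the complete cross-conjugated 6H-isochromen-6-one chromophore.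

**Step 16**
Reactants: 21 (7S,8S)-3-{(E)-2-[(4R,5S)-5-[(2S)-butan-2-yl]-2,2,4-trimethyl-1,3-dioxolan-4-yl]ethenyl}-7,8-(isopropylidenedioxy)-7-methyl-7,8-dihydro-6H-isochromen-6-one
Product: 22 (7S,8S)-5-chloro-3-{(E)-2-[(4R,5S)-5-[(2S)-butan-2-yl]-2,2,4-trimethyl-1,3-dioxolan-4-yl]ethenyl}-7,8-(isopropylidenedioxy)-7-methyl-7,8-dihydro-6H-isochromen-6-one
Conditions: NCS (1.05 equiv), CH2Cl2, −20 → 0 °C
Reagents that add atoms: N-chlorosuccinimide (O=C1CCC(=O)N1Cl)
Why: Electrophilic chlorination should take place at C5, the α-carbon of the doubly vinylogous ester fed by O2 through both C3=C4 and C1=C8a, followed by loss of H-5.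

**Step 17**
Reactants: 22 (7S,8S)-5-chloro-3-{(E)-2-[(4R,5S)-5-[(2S)-butan-2-yl]-2,2,4-trimethyl-1,3-dioxolan-4-yl]ethenyl}-7,8-(isopropylidenedioxy)-7-methyl-7,8-dihydro-6H-isochromen-6-one
Product: 23 (7S,8S)-5-chloro-3-[(1E,3R,4S,5S)-3,4-dihydroxy-3,5-dimethylhept-1-en-1-yl]-7,8-dihydroxy-7-methyl-7,8-dihydro-6H-isochromen-6-one
Conditions: TFA/H2O (4:1), 0 °C; pH 7 phosphate buffer
Reagents that add atoms: none
Why: Acid hydrolysis cleaves both acetonides at the acetal carbon; in TFA the chromophore is O-protonated to a pyrylium-type cation, which should disfavour ionisation of the C8–O and C3'–O bonds.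

**Compound list**
1 | L-isoleucine | CC[C@H](C)[C@H](N)C(=O)O | starting material
2 | (2S,3S)-2-hydroxy-3-methylpentanoic acid | CC[C@H](C)[C@H](O)C(=O)O | intermediate
3 | (2S,3S)-2-hydroxy-N-methoxy-N,3-dimethylpentanamide | CC[C@H](C)[C@H](O)C(=O)N(C)OC | intermediate
4 | 1,4-bis(trimethylsilyl)buta-1,3-diyne | C[Si](C)(C)C#CC#C[Si](C)(C)C | starting material
5 | lithium 4-(trimethylsilyl)buta-1,3-diynide | [Li]C#CC#C[Si](C)(C)C | intermediate (not isolated)
6 | (6S,7S)-6-hydroxy-7-methyl-1-(trimethylsilyl)nona-1,3-diyn-5-one | CC[C@H](C)[C@H](O)C(=O)C#CC#C[Si](C)(C)C | intermediate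
7 | (5R,6S,7S)-5,7-dimethyl-1-(trimethylsilyl)nona-1,3-diyne-5,6-diol | CC[C@H](C)[C@H](O)[C@](C)(O)C#CC#C[Si](C)(C)C | intermediate
8 | (3E,5R,6S,7S)-5,7-dimethyl-1-(trimethylsilyl)non-3-en-1-yne-5,6-diol | CC[C@H](C)[C@H](O)[C@](C)(O)/C=C/C#C[Si](C)(C)C | intermediate
9 | trimethyl{(3E)-4-[(4R,5S)-5-[(2S)-butan-2-yl]-2,2,4-trimethyl-1,3-dioxolan-4-yl]but-3-en-1-yn-1-yl}silane | CC[C@H](C)[C@@H]1OC(C)(C)O[C@]1(C)/C=C/C#C[Si](C)(C)C | intermediate
10 | (4R,5S)-4-[(1E)-4-bromobut-1-en-3-yn-1-yl]-5-[(2S)-butan-2-yl]-2,2,4-trimethyl-1,3-dioxolane | CC[C@H](C)[C@@H]1OC(C)(C)O[C@]1(C)/C=C/C#CBr | intermediate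
11 | 3-methylbut-3-en-2-one | CC(=O)C(C)=C | starting material
12 | triisopropyl[(3-methylbuta-1,3-dien-2-yl)oxy]silane | C=C(C)C(=C)O[Si](C(C)C)(C(C)C)C(C)C | intermediate
13 | 2-bromoprop-2-enal (2-bromoacrolein) | C=C(Br)C=O | starting material
14 | (1R)-1-bromo-3-methyl-4-[(triisopropylsilyl)oxy]cyclohex-3-ene-1-carbaldehyde | O=C[C@]1(Br)CC(C)=C(O[Si](C(C)C)(C(C)C)C(C)C)CC1 | intermediate
15 | (1R)-1-bromo-3-methyl-4-oxocyclohex-2-ene-1-carbaldehyde | O=C[C@]1(Br)C=C(C)C(=O)CC1 | intermediate
16 | (1R,2R,3S)-1-bromo-2,3-dihydroxy-3-methyl-4-oxocyclohexane-1-carbaldehyde | O=C[C@]1(Br)[C@H](O)[C@](C)(O)C(=O)CC1 | intermediate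
17 | (3aR,4R,7aS)-4-bromo-2,2,7a-trimethyl-7-oxohexahydro-1,3-benzodioxole-4-carbaldehyde | O=C[C@]1(Br)[C@@H]2OC(C)(C)O[C@]2(C)C(=O)CC1 | intermediate
18 | (3aS,7aS)-2,2,7a-trimethyl-7-oxo-3a,6,7,7a-tetrahydro-1,3-benzodioxole-4-carbaldehyde | O=CC1=CCC(=O)[C@@]2(C)OC(C)(C)O[C@@H]12 | intermediate (not isolated)
19 | (3aS,7aS)-4-(hydroxymethylidene)-2,2,7a-trimethyl-3a,4-dihydro-1,3-benzodioxol-7(7aH)-one | OC=C1C=CC(=O)[C@@]2(C)OC(C)(C)O[C@@H]12 | intermediate
20 | (3aS,4E,7aS)-4-[({(1Z,3E)-1-bromo-4-[(4R,5S)-5-[(2S)-butan-2-yl]-2,2,4-trimethyl-1,3-dioxolan-4-yl]buta-1,3-dien-2-yl}oxy)methylidene]-2,2,7a-trimethyl-3a,4-dihydro-1,3-benzodioxol-7(7aH)-one | CC[C@H](C)[C@@H]1OC(C)(C)O[C@]1(C)/C=C/C(=C/Br)O/C=C2\C=CC(=O)[C@@]3(C)OC(C)(C)O[C@@H]23 | intermediate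
21 | (7S,8S)-3-{(E)-2-[(4R,5S)-5-[(2S)-butan-2-yl]-2,2,4-trimethyl-1,3-dioxolan-4-yl]ethenyl}-7,8-(isopropylidenedioxy)-7-methyl-7,8-dihydro-6H-isochromen-6-one | CC[C@H](C)[C@@H]1OC(C)(C)O[C@]1(C)/C=C/C2=CC3=CC(=O)[C@@]4(C)OC(C)(C)O[C@H]4C3=CO2 | intermediate
22 | (7S,8S)-5-chloro-3-{(E)-2-[(4R,5S)-5-[(2S)-butan-2-yl]-2,2,4-trimethyl-1,3-dioxolan-4-yl]ethenyl}-7,8-(isopropylidenedioxy)-7-methyl-7,8-dihydro-6H-isochromen-6-one | CC[C@H](C)[C@@H]1OC(C)(C)O[C@]1(C)/C=C/C2=CC3=C(Cl)C(=O)[C@@]4(C)OC(C)(C)O[C@H]4C3=CO2 | intermediate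
23 | (7S,8S)-5-chloro-3-[(1E,3R,4S,5S)-3,4-dihydroxy-3,5-dimethylhept-1-en-1-yl]-7,8-dihydroxy-7-methyl-7,8-dihydro-6H-isochromen-6-one | CC[C@H](C)[C@H](O)[C@](C)(O)/C=C/C1=CC2=C(Cl)C(=O)[C@@](C)(O)[C@@H](O)C2=CO1 | target

**Step count and risks**
Total steps: 17. Longest linear sequence: 11 (steps 1–7, then 14–17, from L-isoleucine).

Most likely to fail, riskiest first:

Step 14 (Proposed new method). The ambident vinylogous acid may be alkenylated on carbon (C8a or C5) or on the C6 oxygen, or the cationic gold may oligomerise the bromoenyne before O–H addition. The fallback uses known chemistry and sets out from 10 and 19. Hydroiodination of the 1-bromoalkyne 10 (LiI, AcOH, cat. Pd(OAc)2, rt; iodide adds anti at the substituted carbon) should give the bromo-iodo diene (4R,5S)-4-[(1E,3Z)-4-bromo-3-iodobuta-1,3-dien-1-yl]-5-[(2S)-butan-2-yl]-2,2,4-trimethyl-1,3-dioxolane F1. An Ullmann-type C–O coupling of 19 with F1 (CuI, 1,10-phenanthroline, Cs2CO3, toluene, 80 °C) should then engage the C–I bond before the C–Br bond with retention of alkene geometry, and comes back to the route at 20.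

Step 15. The palladium enolate may be protonated instead of eliminating (reductive Heck outcome), β-hydride elimination may stall because H-4a is anti to palladium after syn insertion, or the acid-sensitive divinyl ether may hydrolyse before it cyclises. The fallback sets out from 20 and keeps the C4–C4a ring closure but makes it a radical event: (Me3Si)3SiH and AIBN in benzene at 80 °C generate the vinyl radical at C4, which should close 6-exo-trig onto C4a (its E/Z inversion is fast, so geometry no longer matters) to give the 4a,5-dihydro compound (7S,8S)-3-{(E)-2-[(4R,5S)-5-[(2S)-butan-2-yl]-2,2,4-trimethyl-1,3-dioxolan-4-yl]ethenyl}-7,8-(isopropylidenedioxy)-7-methyl-4a,5,7,8-tetrahydro-6H-isochromen-6-one F2 as a mixture at C4a. DDQ in dioxane then removes hydride from the doubly activated C4a and a proton from C5, and comes back to the route at 21.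

Step 11. Osmylation of the hindered enone may be slow and may discriminate poorly between the bromine and formyl flanks of C8a, which would erode the configurational relay into C7 and C8. The fallback sets out from 15 and replaces steric control by hydrogen-bond delivery. Chemoselective reduction of the aldehyde (NaBH4, CH2Cl2/MeOH, −78 °C) gives (4R)-4-bromo-4-(hydroxymethyl)-2-methylcyclohex-2-en-1-one F3. Stoichiometric OsO4 with TMEDA (CH2Cl2, −78 °C) should deliver both oxygens to the face of the hydroxymethyl group, which is the face required, giving (2S,3R,4S)-4-bromo-2,3-dihydroxy-4-(hydroxymethyl)-2-methylcyclohexan-1-one F4. Acetonide formation on the cis-1,2-diol (2-methoxypropene, PPTS) gives (3aR,4S,7aS)-4-bromo-4-(hydroxymethyl)-2,2,7a-trimethyltetrahydro-1,3-benzodioxol-7(3aH)-one F5, and oxidation of the primary alcohol with triacetoxy periodinane (DMP) comes back to the route at 17.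

**Further compounds**
F1 | step 14 | (4R,5S)-4-[(1E,3Z)-4-bromo-3-iodobuta-1,3-dien-1-yl]-5-[(2S)-butan-2-yl]-2,2,4-trimethyl-1,3-dioxolane | CC[C@H](C)[C@@H]1OC(C)(C)O[C@]1(C)/C=C/C(I)=C/Br
F2 | step 15 | (7S,8S)-3-{(E)-2-[(4R,5S)-5-[(2S)-butan-2-yl]-2,2,4-trimethyl-1,3-dioxolan-4-yl]ethenyl}-7,8-(isopropylidenedioxy)-7-methyl-4a,5,7,8-tetrahydro-6H-isochromen-6-one | CC[C@H](C)[C@@H]1OC(C)(C)O[C@]1(C)/C=C/C2=CC3CC(=O)[C@@]4(C)OC(C)(C)O[C@H]4C3=CO2
F3 | step 11 | (4R)-4-bromo-4-(hydroxymethyl)-2-methylcyclohex-2-en-1-one | OC[C@]1(Br)C=C(C)C(=O)CC1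
F4 | step 11 | (2S,3R,4S)-4-bromo-2,3-dihydroxy-4-(hydroxymethyl)-2-methylcyclohexan-1-one | OC[C@]1(Br)[C@H](O)[C@](C)(O)C(=O)CC1
F5 | step 11 | (3aR,4S,7aS)-4-bromo-4-(hydroxymethyl)-2,2,7a-trimethyltetrahydro-1,3-benzodioxol-7(3aH)-one | OC[C@]1(Br)[C@@H]2OC(C)(C)O[C@]2(C)C(=O)CC1
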